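## Retrosynthetic overview

1. Lepadin H ⇒ (remove Boc and TBS; form the C3–O ester bond by Mitsunobu inversion) all-cis N-Boc-5-alkyl-2-methyldecahydroquinolin-3-ol ⇒ (all-syn hydrogenation from one face, with C5 controlling C2, C3, C4a and C8a) flat (5S)-5-alkyl-2-methyl-5,6,7,8-tetrahydroquinolin-3-ol.
2. Key disconnection: bonds C8a–C4a and C3–C4 of that pyridinol ⇒ an acyclic 2-alkyl-5-ethoxy-4-methyloxazole carrying a vinyl group (intramolecular oxazole–olefin [4+2], opening of the oxygen bridge, loss of EtOH).
3. Enabling feature: N1–C2(CH3)–C3(O) of ring A (the azacycle) is an alanine unit and maps onto N3–C4(CH3)–C5(OEt) of the oxazole. C8a is oxazole C2, C4a=C4 is a vinyl group on C5, and C5–C6–C7–C8 of ring B (the carbocycle) is the four-carbon tether. H2, H4a, H5 and H8a lie on one face, so a flat ring A can be reduced from a single side.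
4. Oxazole ⇒ alanine ethyl ester + (5S,10R)-5-ethenyl-10-silyloxytridecanoic acid ⇒ copper-catalysed asymmetric SN2' alkylation (sets C5) of methyl (E)-7-bromohept-5-enoate with a Grignard reagent built from (R)-2-propyloxirane (C5').
5. Ring order: the temporary oxazole ring is made first. In the key step ring B closes through C8a–C4a, and ring A, completed by C3–C4, is the last ring of the skeleton. The oxazole ring is consumed in the same operation.

Key step: step 10

Remark: the locants N1–C8a and C1'–C8' of the target are used for all intermediates. (R)-2-Propyloxirane is taken as a commercial compound. The Taniaphos enantiomer in step 6 is the one whose established sense of induction gives the 5S centre.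

## Route

Step 1
Reactants: 1 (R)-2-propyloxirane; 2 allylmagnesium bromide
Product: 3 (R)-oct-1-en-5-ol
Conditions: CuI (10 mol %), THF/Et2O, −40 to 0 °C; aq. work-up
Reagents that add atoms: none
Why: Copper-catalysed SN2 opening of a terminal epoxide by a Grignard reagent occurs at the unsubstituted carbon, so the C–O stereocentre of 1 passes unchanged into 3 as the future C5' (R).

Step 2
Reactants: 3 (R)-oct-1-en-5-ol
Product: 4 (R)-tert-butyldimethyl(oct-1-en-5-yloxy)silane
Conditions: TBSCl, imidazole, DMF, rt
Reagents that add atoms: tert-butyldimethylsilyl chloride CC(C)(C)[Si](C)(C)Cl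
Why: Standard silyl ether formation; an aryl-free silyl group is chosen because it should survive Grignard formation, base, POCl3/Et3N, 180 °C and ring hydrogenation, and it is cleaved together with Boc at the end.

Step 3
Reactants: 4 (R)-tert-butyldimethyl(oct-1-en-5-yloxy)silane
Product: 6 (R)-5-(tert-butyldimethylsilyloxy)octan-1-ol, via alkylborane 5 (not isolated)
Conditions: 9-BBN, THF, 0 °C to rt; then NaOH, H2O2, 0 °C
Reagents that add atoms: hydrogen peroxide OO
Why: Anti-Markovnikov hydroboration–oxidation of a terminal alkene gives the primary alcohol and completes the C1'–C4' chain without touching C5'.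

Step 4
Reactants: 6 (R)-5-(tert-butyldimethylsilyloxy)octan-1-ol
Product: 7 (R)-1-bromo-5-(tert-butyldimethylsilyloxy)octane
Conditions: CBr4, PPh3, CH2Cl2, 0 °C
Reagents that add atoms: carbon tetrabromide BrC(Br)(Br)Br
Why: The Appel reaction converts a primary alcohol into the bromide under neutral conditions that leave the silyl ether intact.

Step 5
Reactants: 8 methyl hex-5-enoate; 9 (E)-1,4-dibromobut-2-ene
Product: 10 methyl (E)-7-bromohept-5-enoate
Conditions: second-generation Grubbs catalyst RuCl2(=CHPh)(PCy3)(H2IMes) (3 mol %), 9 in excess, CH2Cl2, 40 °C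
Reagents that add atoms: none
Why: Olefin cross metathesis of a terminal alkene with a symmetrical 1,4-dihalobutene is a known route to (E)-allylic halides; the E geometry is the thermodynamic outcome, and any minor Z isomer is removed by chromatography.

Step 6
Reactants: 7 (R)-1-bromo-5-(tert-butyldimethylsilyloxy)octane; 10 methyl (E)-7-bromohept-5-enoate
Product: 12 methyl (5S,10R)-10-(tert-butyldimethylsilyloxy)-5-ethenyltridecanoate, via Grignard reagent 11 (not isolated)
Conditions: 7, Mg, Et2O, reflux; then added to 10, CuBr·SMe2 (5 mol %), Taniaphos (C5H5)Fe[C5H3(PPh2)CH(NMe2)C6H4-2-PPh2] (6 mol %), CH2Cl2, −75 °C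
Reagents that add atoms: none
Why: Asymmetric allylic alkylation of an aliphatic (E)-allyl bromide with an alkyl Grignard reagent under monovalent-copper/ferrocenyl diphosphine catalysis proceeds in the SN2' sense and creates the vinyl-bearing centre C5 (S) under ligand control; the remote methyl ester is inert at −75 °C.

Step 7
Reactants: 12 methyl (5S,10R)-10-(tert-butyldimethylsilyloxy)-5-ethenyltridecanoate
Product: 13 (5S,10R)-10-(tert-butyldimethylsilyloxy)-5-ethenyltridecanoic acid
Conditions: LiOH, THF/MeOH/H2O, rt; then 1 M HCl to pH 4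
Reagents that add atoms: lithium hydroxide [Li+].[OH-]
Why: Saponification of an unhindered methyl ester; neither stereocentre is acidic and the silyl ether tolerates dilute base.

Step 8
Reactants: 13 (5S,10R)-10-(tert-butyldimethylsilyloxy)-5-ethenyltridecanoic acid; 14 L-alanine ethyl ester hydrochloride
Product: 15 ethyl N-[(5S,10R)-10-(tert-butyldimethylsilyloxy)-5-ethenyltridecanoyl]-L-alaninate
Conditions: EDC·HCl, HOBt (cat.), iPr2NEt, CH2Cl2, 0 °C to rt
Reagents that add atoms: none
Why: Carbodiimide amide coupling brings in N1, C2, its methyl group and C3; the alanine centre is erased in step 9, so its integrity does not matter.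

Step 9
Reactants: 15 ethyl N-[(5S,10R)-10-(tert-butyldimethylsilyloxy)-5-ethenyltridecanoyl]-L-alaninate
Product: 16 2-[(4S,9R)-9-(tert-butyldimethylsilyloxy)-4-ethenyldodecyl]-5-ethoxy-4-methyl-1,3-oxazole
Conditions: POCl3, Et3N, toluene, 80 °C
Reagents that add atoms: none
Why: Robinson–Gabriel-type cyclodehydration of an N-acylalanine ester (the ester oxygen attacks the activated amide carbon, then the α-proton is lost) is the established entry to 5-alkoxy-4-methyloxazoles, and the excess base protects the silyl ether.

Step 10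
Reactants: 16 2-[(4S,9R)-9-(tert-butyldimethylsilyloxy)-4-ethenyldodecyl]-5-ethoxy-4-methyl-1,3-oxazole
Product: 18 (5S)-5-[(5R)-5-(tert-butyldimethylsilyloxy)octyl]-2-methyl-5,6,7,8-tetrahydroquinolin-3-ol, via oxa-bridged cycloadduct 17 (not isolated)
Conditions: 1,2-dichlorobenzene (0.01 M), AcOH (10 mol %), BHT (cat.), 180 °C, sealed tube
Reagents that add atoms: none
Why: The 2-azadiene C8a=N1–C2=C3 of the oxazole adds across the tethered vinyl group C4a=C4 in a thermal intramolecular [4+2] cycloaddition to give the 7-oxa-2-azabicyclo[2.2.1]heptene 17, whose oxygen bridge opens at C8a–O with loss of H4a, after which the C3 hemiketal expels ethanol and the product tautomerises to the aromatic pyridinol 18, so a reversible cycloaddition is drained irreversibly. The closest known reaction types are the intramolecular Kondrat'eva pyridine synthesis (oxazole–olefin Diels–Alder reaction) and the thermal addition of 5-ethoxy-4-methyloxazole to unactivated cis-alkenes used for pyridoxine. Ring B closes through the C8a–C4a bond as a six-membered ring over the four-carbon tether C5–C8 (fused mode of an intramolecular Diels–Alder reaction), and ring A is closed by the same [4+2] event, completed by the C3–C4 bond, and freed as the six-membered ring N1, C2, C3, C4, C4a, C8a when the oxazole oxygen leaves C8a. No lasting stereocentre is formed: the three sp3 centres of 17 (C3, C4a, C8a) are erased on aromatisation, so endo/exo and facial selectivity are irrelevant, while C5 and C5' are untouched because neither is acidic. The step needs regioselectivity (C8a to the internal and C3 to the terminal alkene carbon), which the tether length secures because the crossed mode would give a strained bridged seven-membered ring; it also needs loss of ethanol rather than water, which the ketal-type carbon C3 and the trace of acetic acid secure, and high dilution suppresses intermolecular addition.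

Step 11
Reactants: 18 (5S)-5-[(5R)-5-(tert-butyldimethylsilyloxy)octyl]-2-methyl-5,6,7,8-tetrahydroquinolin-3-ol
Product: 19 (2S,3S,4aS,5S,8aR)-5-[(5R)-5-(tert-butyldimethylsilyloxy)octyl]-2-methyldecahydroquinolin-3-ol
Conditions: H2 (50 bar), 5% Rh/Al2O3, EtOH/AcOH 10:1, 50 °C
Reagents that add atoms: none
Why: Heterogeneous all-syn hydrogenation of 2,6-dialkylpyridin-3-ols is known to give all-cis piperidin-3-ols; here the C5 chain, held pseudoaxial by peri strain with H4, shields one face, so H2, H3, H4a and H8a should all be delivered cis to H5, which sets C2 (S), C3 (S), C4a (S) and C8a (R).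

Step 12
Reactants: 19 (2S,3S,4aS,5S,8aR)-5-[(5R)-5-(tert-butyldimethylsilyloxy)octyl]-2-methyldecahydroquinolin-3-ol
Product: 20 tert-butyl (2S,3S,4aS,5S,8aR)-5-[(5R)-5-(tert-butyldimethylsilyloxy)octyl]-3-hydroxy-2-methyldecahydroquinoline-1-carboxylate
Conditions: Boc2O, THF, 55 °C
Reagents that add atoms: di-tert-butyl dicarbonate CC(C)(C)OC(=O)OC(=O)OC(C)(C)C
Why: Carbamate formation is selective for nitrogen when no acyl-transfer catalyst is present, and it removes the nucleophilicity of N1 that would otherwise cause aziridinium participation at C3 in step 14.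

Step 13
Reactants: 21 (E)-hex-2-enal; 22 malonic acid
Product: 24 (2E,4E)-octa-2,4-dienoic acid, via hexenylidenemalonic acid 23 (not isolated)
Conditions: pyridine, piperidine (cat.), 90 °C
Reagents that add atoms: none
Why: The Doebner modification of the Knoevenagel condensation (as used for sorbic acid) gives the dienoic acid after decarboxylation, with the new double bond formed in the thermodynamically preferred E geometry.

Step 14
Reactants: 20 tert-butyl (2S,3S,4aS,5S,8aR)-5-[(5R)-5-(tert-butyldimethylsilyloxy)octyl]-3-hydroxy-2-methyldecahydroquinoline-1-carboxylate; 24 (2E,4E)-octa-2,4-dienoic acid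
Product: 25 tert-butyl (2S,3R,4aS,5S,8aR)-5-[(5R)-5-(tert-butyldimethylsilyloxy)octyl]-2-methyl-3-[(2E,4E)-octa-2,4-dienoyloxy]decahydroquinoline-1-carboxylate
Conditions: PPh3, DIAD, toluene, 0 °C to rt
Reagents that add atoms: none
Why: In the Mitsunobu reaction the dienoate displaces the alkoxyphosphonium group by SN2, inverting C3 from S to R and installing the ester in one operation; in the N-Boc conformer (2-methyl and C8 axial through A(1,3) strain) the C3–O bond is equatorial, so no antiperiplanar hydrogen is available for elimination and the axial trajectory is flanked only by H4a.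

Step 15
Reactants: 25 tert-butyl (2S,3R,4aS,5S,8aR)-5-[(5R)-5-(tert-butyldimethylsilyloxy)octyl]-2-methyl-3-[(2E,4E)-octa-2,4-dienoyloxy]decahydroquinoline-1-carboxylate
Product: 26 lepadin H
Conditions: TFA/CH2Cl2/H2O 10:10:1, 0 °C to rt; aq. NaHCO3 work-up
Reagents that add atoms: none
Why: Acidolysis removes the tert-butyl carbamate and the secondary silyl ether together, while the dienoate ester and all six stereocentres are inert to acid.

## Compound list

1 | (R)-2-propyloxirane | CCC[C@@H]1CO1 | starting material
2 | allylmagnesium bromide | C=CC[Mg]Br | starting material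
3 | (R)-oct-1-en-5-ol | C=CCC[C@H](O)CCC | intermediate
4 | (R)-tert-butyldimethyl(oct-1-en-5-yloxy)silane | C=CCC[C@H](O[Si](C)(C)C(C)(C)C)CCC | intermediate
5 | 9-[(5R)-5-(tert-butyldimethylsilyloxy)octyl]-9-borabicyclo[3.3.1]nonane | C1CC2CCCC(C1)B2CCCC[C@H](O[Si](C)(C)C(C)(C)C)CCC | intermediate (not isolated)
6 | (R)-5-(tert-butyldimethylsilyloxy)octan-1-ol | OCCCC[C@H](O[Si](C)(C)C(C)(C)C)CCC | intermediate
7 | (R)-1-bromo-5-(tert-butyldimethylsilyloxy)octane | BrCCCC[C@H](O[Si](C)(C)C(C)(C)C)CCC | intermediate
8 | methyl hex-5-enoate | COC(=O)CCCC=C | starting material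
9 | (E)-1,4-dibromobut-2-ene | BrC/C=C/CBr | starting material
10 | methyl (E)-7-bromohept-5-enoate | COC(=O)CCC/C=C/CBr | intermediate
11 | [(5R)-5-(tert-butyldimethylsilyloxy)octyl]magnesium bromide | Br[Mg]CCCC[C@H](O[Si](C)(C)C(C)(C)C)CCC | intermediate (not isolated)
12 | methyl (5S,10R)-10-(tert-butyldimethylsilyloxy)-5-ethenyltridecanoate | COC(=O)CCC[C@@H](C=C)CCCC[C@H](O[Si](C)(C)C(C)(C)C)CCC | intermediate
13 | (5S,10R)-10-(tert-butyldimethylsilyloxy)-5-ethenyltridecanoic acid | OC(=O)CCC[C@@H](C=C)CCCC[C@H](O[Si](C)(C)C(C)(C)C)CCC | intermediate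
14 | L-alanine ethyl ester hydrochloride | CCOC(=O)[C@H](C)N.Cl | starting material
15 | ethyl N-[(5S,10R)-10-(tert-butyldimethylsilyloxy)-5-ethenyltridecanoyl]-L-alaninate | CCOC(=O)[C@H](C)NC(=O)CCC[C@@H](C=C)CCCC[C@H](O[Si](C)(C)C(C)(C)C)CCC | intermediate
16 | 2-[(4S,9R)-9-(tert-butyldimethylsilyloxy)-4-ethenyldodecyl]-5-ethoxy-4-methyl-1,3-oxazole | CCOc1oc(CCC[C@@H](C=C)CCCC[C@H](O[Si](C)(C)C(C)(C)C)CCC)nc1C | intermediate
17 | oxa-bridged [4+2] adduct (7-oxa-2-azabicyclo[2.2.1]hept-2-ene fused to ring B; endo/exo mixture, so the transient centres C3, C4a and C8a are left open) | CCOC12CC3[C@@H](CCCC[C@H](O[Si](C)(C)C(C)(C)C)CCC)CCCC3(O1)N=C2C | intermediate (not isolated)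
18 | (5S)-5-[(5R)-5-(tert-butyldimethylsilyloxy)octyl]-2-methyl-5,6,7,8-tetrahydroquinolin-3-ol | Cc1nc2c(cc1O)[C@@H](CCCC[C@H](O[Si](C)(C)C(C)(C)C)CCC)CCC2 | intermediate
19 | (2S,3S,4aS,5S,8aR)-5-[(5R)-5-(tert-butyldimethylsilyloxy)octyl]-2-methyldecahydroquinolin-3-ol | O[C@H]1C[C@H]2[C@@H](CCCC[C@H](O[Si](C)(C)C(C)(C)C)CCC)CCC[C@H]2N[C@H]1C | intermediate
20 | tert-butyl (2S,3S,4aS,5S,8aR)-5-[(5R)-5-(tert-butyldimethylsilyloxy)octyl]-3-hydroxy-2-methyldecahydroquinoline-1-carboxylate | O[C@H]1C[C@H]2[C@@H](CCCC[C@H](O[Si](C)(C)C(C)(C)C)CCC)CCC[C@H]2N(C(=O)OC(C)(C)C)[C@H]1C | intermediate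
21 | (E)-hex-2-enal | CCC/C=C/C=O | starting material
22 | malonic acid | OC(=O)CC(=O)O | starting material
23 | 2-[(E)-hex-2-en-1-ylidene]propanedioic acid | CCC/C=C/C=C(C(=O)O)C(=O)O | intermediate (not isolated)
24 | (2E,4E)-octa-2,4-dienoic acid | CCC/C=C/C=C/C(=O)O | intermediate
25 | tert-butyl (2S,3R,4aS,5S,8aR)-5-[(5R)-5-(tert-butyldimethylsilyloxy)octyl]-2-methyl-3-[(2E,4E)-octa-2,4-dienoyloxy]decahydroquinoline-1-carboxylate | CCC/C=C/C=C/C(=O)O[C@@H]1C[C@H]2[C@@H](CCCC[C@H](O[Si](C)(C)C(C)(C)C)CCC)CCC[C@H]2N(C(=O)OC(C)(C)C)[C@H]1C | intermediate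
26 | lepadin H, (2S,3R,4aS,5S,8aR)-5-[(5R)-5-hydroxyoctyl]-2-methyldecahydroquinolin-3-yl (2E,4E)-octa-2,4-dienoate | CCC/C=C/C=C/C(=O)O[C@@H]1C[C@H]2[C@@H](CCCC[C@H](O)CCC)CCC[C@H]2N[C@H]1C | target

## Step count and risks

Total step count: 15.
Longest linear sequence: 13 steps (1, 2, 3, 4, 6, 7, 8, 9, 10, 11, 12, 14, 15).

**Step 10.**
- **Risk:** the unactivated vinyl group may add so slowly that thermal degradation or adventitious hydrolysis of the alkoxyoxazole outruns cycloaddition. The bridge may also open with loss of water instead of ethanol.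
- **Fallback:** a temporary activating group on the dienophile switches the cycloaddition to normal electron demand. The fallback sets out from 16.
- Cross metathesis with acrylic acid (second-generation Hoveyda–Grubbs catalyst RuCl2(=CH-C6H4-2-OiPr)(H2IMes), CH2Cl2, 40 °C) should give (2E,4S,9R)-9-(tert-butyldimethylsilyloxy)-4-[3-(5-ethoxy-4-methyl-1,3-oxazol-2-yl)propyl]dodec-2-enoic acid F1.
- Its electron-poor alkene should undergo the same intramolecular cycloaddition in toluene at or below 110 °C and lose ethanol, giving (5S)-5-[(5R)-5-(tert-butyldimethylsilyloxy)octyl]-3-hydroxy-2-methyl-5,6,7,8-tetrahydroquinoline-4-carboxylic acid F2.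
- Further heating (1,2-dichlorobenzene, 180 °C) should expel CO2 through the β-keto-acid tautomer and come back to the route at 18.
- This is the intramolecular form of the known decarboxylative cycloaddition of alkoxyoxazoles with acrylic acid.

**Step 11.**
- **Risk:** facial discrimination by the C5 chain may be poor. Half-reduced enamine or ketone tautomers may desorb and re-add hydrogen from the other side (trans fusion or epimers at C2/C3), and hydrogenolysis of the C3–O bond is possible.
- **Fallback:** homogeneous catalyst control replaces substrate control on a metal surface. The fallback sets out from 18.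
- N-Benzylation (BnBr, MeCN, 80 °C) should give (5S)-1-benzyl-5-[(5R)-5-(tert-butyldimethylsilyloxy)octyl]-3-hydroxy-2-methyl-5,6,7,8-tetrahydroquinolin-1-ium bromide F3.
- Asymmetric hydrogenation of this pyridinium salt ([Ir(cod)Cl]2, SegPhos in the antipode matched to C5, H2 50 bar, CH2Cl2/iPrOH), a reaction type known for hydroxy-substituted N-benzylpyridinium salts, should give (2S,3S,4aS,5S,8aR)-1-benzyl-5-[(5R)-5-(tert-butyldimethylsilyloxy)octyl]-2-methyldecahydroquinolin-3-ol F4.
- Hydrogenolysis (H2, Pd(OH)2/C, EtOH) comes back to the route at 19.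

**Step 14.**
- **Risk:** formation and displacement of the bulky alkoxyphosphonium ion at the hindered C3 may be slow with a weakly acidic dienoic acid. The result would be recovered alcohol, elimination towards the C3–C4 olefin, or acyl transfer with retention.
- **Fallback:** a two-stage stereospecific displacement with a small, isolable leaving group and a pre-formed naked carboxylate replaces the redox condensation. The fallback sets out from 20 and 24.
- ClCH2SO2Cl in pyridine at 0 °C should give tert-butyl (2S,3S,4aS,5S,8aR)-5-[(5R)-5-(tert-butyldimethylsilyloxy)octyl]-3-(chloromethanesulfonyloxy)-2-methyldecahydroquinoline-1-carboxylate F5.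
- Acid 24 with Cs2CO3 in MeOH, followed by drying, gives caesium (2E,4E)-octa-2,4-dienoate F6.
- Heating F5 with F6 and 18-crown-6 in toluene at 70 °C should bring about SN2 inversion and come back to the route at 25.

## Further compounds

F1 | step 10 | (2E,4S,9R)-9-(tert-butyldimethylsilyloxy)-4-[3-(5-ethoxy-4-methyl-1,3-oxazol-2-yl)propyl]dodec-2-enoic acid | CCOc1oc(CCC[C@@H](/C=C/C(=O)O)CCCC[C@H](O[Si](C)(C)C(C)(C)C)CCC)nc1C
F2 | step 10 | (5S)-5-[(5R)-5-(tert-butyldimethylsilyloxy)octyl]-3-hydroxy-2-methyl-5,6,7,8-tetrahydroquinoline-4-carboxylic acid | Cc1nc2c(c(C(=O)O)c1O)[C@@H](CCCC[C@H](O[Si](C)(C)C(C)(C)C)CCC)CCC2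
F3 | step 11 | (5S)-1-benzyl-5-[(5R)-5-(tert-butyldimethylsilyloxy)octyl]-3-hydroxy-2-methyl-5,6,7,8-tetrahydroquinolin-1-ium bromide | Cc1[n+](Cc3ccccc3)c2c(cc1O)[C@@H](CCCC[C@H](O[Si](C)(C)C(C)(C)C)CCC)CCC2.[Br-]
F4 | step 11 | (2S,3S,4aS,5S,8aR)-1-benzyl-5-[(5R)-5-(tert-butyldimethylsilyloxy)octyl]-2-methyldecahydroquinolin-3-ol | O[C@H]1C[C@H]2[C@@H](CCCC[C@H](O[Si](C)(C)C(C)(C)C)CCC)CCC[C@H]2N(Cc3ccccc3)[C@H]1C
F5 | step 14 | tert-butyl (2S,3S,4aS,5S,8aR)-5-[(5R)-5-(tert-butyldimethylsilyloxy)octyl]-3-(chloromethanesulfonyloxy)-2-methyldecahydroquinoline-1-carboxylate | ClCS(=O)(=O)O[C@H]1C[C@H]2[C@@H](CCCC[C@H](O[Si](C)(C)C(C)(C)C)CCC)CCC[C@H]2N(C(=O)OC(C)(C)C)[C@H]1C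
F6 | step 14 | caesium (2E,4E)-octa-2,4-dienoate | CCC/C=C/C=C/C(=O)[O-].[Cs+]
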